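**Retrosynthetic overview**

- The route rests on one feature: O1, C7a, C3a, C3 and C2 of the furan ring, together with ring B (C1'–C6'), are the skeleton of an ortho-hydroxystilbene. The target differs from that stilbene only by the O1–C2 bond and two fewer hydrogens, so the last skeletal bond is O1–C2, made by oxidising a stilbene whose only free hydroxyl is the future O1.
- The C2=C3 alkene is cut next: Horner–Wadsworth–Emmons olefination of a ring A salicylaldehyde (formyl carbon = C3) with a ring B benzylic phosphonate (benzylic carbon = C2).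
- Ring A comes from 2,4,6-trihydroxybenzaldehyde. A 4-O-prenyl ether undergoes aromatic Claisen rearrangement (para position blocked by the formyl group) to place the 1,1-dimethylallyl group at the future C7. Two MOM groups then cap O4 and O6, and the hindered O2 is capped as an allyl ether for the olefination only.
- Ring B comes from 3-hydroxy-5-methoxybenzaldehyde by bromination para to the hydroxyl, MOM protection, Stille prenylation, reduction, bromide formation and Arbuzov reaction.
- Both benzene rings are bought. The furan ring is the only ring formed, in the penultimate step, and removal of three MOM groups ends the route.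

Key step: step 13

Remark: atom numbers follow the benzofuran numbering of the target (O1, C2, C3, C3a, C4–C7, C7a; ring B C1'–C6'). The target has no stereocentre; the only stereochemical element on the way is the E alkene of the stilbene. Stannane 11 is taken as a purchased reagent.

**Route**

Step 1
Reactants: 1 2,4,6-trihydroxybenzaldehyde; 2 prenyl bromide (1-bromo-3-methylbut-2-ene)
Product: 3 2,6-dihydroxy-4-[(3-methylbut-2-en-1-yl)oxy]benzaldehyde
Conditions: K2CO3 (1.05 equiv), 2 (1.0 equiv), acetone, 0 °C → rt
Reagents that add atoms: none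
Why: Williamson ether synthesis: one equivalent of K2CO3 ionises only the 4-hydroxyl, which is para to the formyl group and the most acidic, while the two ortho hydroxyls are held in hydrogen bonds to the carbonyl, so O-alkylation by the allylic bromide should occur at O4.

Step 2
Reactants: 3 2,6-dihydroxy-4-[(3-methylbut-2-en-1-yl)oxy]benzaldehyde
Product: 5 2,4,6-trihydroxy-3-(2-methylbut-3-en-2-yl)benzaldehyde, via ortho-dienone 4 (not isolated)
Conditions: PhNEt2 (degassed), 190 °C, sealed tube, Ar
Reagents that add atoms: none
Why: Aromatic Claisen rearrangement: the [3,3] shift carries the allyl unit with inversion to the ortho carbon (C3 and C5 are equivalent by symmetry) to give dienone 4, which can only enolise to the phenol because the para carbon bears the formyl group, and the basic amine solvent suppresses acid-promoted addition of a flanking hydroxyl to the new vinyl group.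

Step 3
Reactants: 5 2,4,6-trihydroxy-3-(2-methylbut-3-en-2-yl)benzaldehyde
Product: 6 2-hydroxy-4,6-bis(methoxymethoxy)-3-(2-methylbut-3-en-2-yl)benzaldehyde
Conditions: MOMCl (2.2 equiv), i-Pr2NEt, CH2Cl2, 0 °C
Reagents that add atoms: chloromethyl methyl ether (MOMCl), COCCl
Why: Base-mediated MOM etherification of phenols: O4 (para to the formyl group) reacts first, and of the two chelated ortho hydroxyls the one at C6 is open whereas the one at C2 is wedged between the quaternary carbon and the formyl group, so with two equivalents of MOMCl and a mild amine base the second acetal should form at O6 and leave O2 free.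

Step 4
Reactants: 6 2-hydroxy-4,6-bis(methoxymethoxy)-3-(2-methylbut-3-en-2-yl)benzaldehyde
Product: 7 2-(allyloxy)-4,6-bis(methoxymethoxy)-3-(2-methylbut-3-en-2-yl)benzaldehyde
Conditions: allyl bromide, K2CO3, DMF, 50 °C
Reagents that add atoms: allyl bromide, C=CCBr
Why: Williamson etherification of the remaining hindered, chelated phenol with a small allylic halide in a dipolar solvent; the allyl ether keeps a phenoxide, which would deactivate the aldehyde, out of the olefination and can later be removed without acid or hydride.

Step 5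
Reactants: 8 3-hydroxy-5-methoxybenzaldehyde
Product: 9 2-bromo-5-hydroxy-3-methoxybenzaldehyde
Conditions: NBS (1.0 equiv), MeCN, −20 → 0 °C
Reagents that add atoms: N-bromosuccinimide, O=C1CCC(=O)N1Br
Why: Electrophilic aromatic bromination: the free hydroxyl is the strongest donor on the ring and directs para, to the carbon that is also ortho to the methoxy group, so one equivalent of NBS in a polar solvent at low temperature should give the 2-bromide as the main isomer, with any ortho-hydroxy bromide removed by chromatography.

Step 6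
Reactants: 9 2-bromo-5-hydroxy-3-methoxybenzaldehyde
Product: 10 2-bromo-3-methoxy-5-(methoxymethoxy)benzaldehyde
Conditions: MOMCl, i-Pr2NEt, CH2Cl2, 0 °C → rt
Reagents that add atoms: chloromethyl methyl ether (MOMCl), COCCl
Why: Standard MOM etherification of an unhindered phenol with MOMCl and a hindered amine; the aldehyde and the aryl bromide are inert.

Step 7
Reactants: 10 2-bromo-3-methoxy-5-(methoxymethoxy)benzaldehyde; 11 tributyl(3-methylbut-2-en-1-yl)stannane
Product: 12 3-methoxy-5-(methoxymethoxy)-2-(3-methylbut-2-en-1-yl)benzaldehyde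
Conditions: Pd(PPh3)4 (5 mol %), DMF, 100 °C
Reagents that add atoms: none
Why: Stille cross-coupling: oxidative addition of zerovalent palladium into the C–Br bond (helped by the ortho formyl group), transmetalation from the allylic stannane and reductive elimination at the less substituted allyl terminus should give the linear prenyl arene, under neutral conditions that spare the aldehyde and the MOM acetal.

Step 8
Reactants: 12 3-methoxy-5-(methoxymethoxy)-2-(3-methylbut-2-en-1-yl)benzaldehyde
Product: 13 [3-methoxy-5-(methoxymethoxy)-2-(3-methylbut-2-en-1-yl)phenyl]methanol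
Conditions: NaBH4, MeOH, 0 °C
Reagents that add atoms: none
Why: Hydride reduction of the aldehyde by NaBH4; the acetal and the trisubstituted alkene are untouched.

Step 9
Reactants: 13 [3-methoxy-5-(methoxymethoxy)-2-(3-methylbut-2-en-1-yl)phenyl]methanol
Product: 15 1-(bromomethyl)-3-methoxy-5-(methoxymethoxy)-2-(3-methylbut-2-en-1-yl)benzene, via benzylic mesylate 14 (not isolated)
Conditions: MsCl, Et3N, CH2Cl2, 0 °C; then LiBr, THF, rt
Reagents that add atoms: lithium bromide, [Li+].[Br-]
Why: Mesylation followed by SN2 displacement with bromide converts the electron-rich benzylic alcohol into the bromide without free HBr, so the prenyl alkene and the MOM acetal should survive.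

Step 10
Reactants: 15 1-(bromomethyl)-3-methoxy-5-(methoxymethoxy)-2-(3-methylbut-2-en-1-yl)benzene
Product: 17 diethyl [3-methoxy-5-(methoxymethoxy)-2-(3-methylbut-2-en-1-yl)benzyl]phosphonate, via phosphonium bromide 16 (not isolated)
Conditions: P(OEt)3 (neat, excess), 130 °C
Reagents that add atoms: triethyl phosphite, CCOP(OCC)OCC
Why: Michaelis–Arbuzov reaction: the phosphite displaces the benzylic bromide to give phosphonium salt 16, which bromide dealkylates to the phosphonate.

Step 11
Reactants: 17 diethyl [3-methoxy-5-(methoxymethoxy)-2-(3-methylbut-2-en-1-yl)benzyl]phosphonate; 7 2-(allyloxy)-4,6-bis(methoxymethoxy)-3-(2-methylbut-3-en-2-yl)benzaldehyde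
Product: 19 (E)-2-(allyloxy)-3'-methoxy-4,5',6-tris(methoxymethoxy)-3-(2-methylbut-3-en-2-yl)-2'-(3-methylbut-2-en-1-yl)stilbene, via sodium phosphonate carbanion 18 (not isolated)
Conditions: NaH, 15-crown-5 (cat.), THF, 0 °C → rt
Reagents that add atoms: none
Why: Horner–Wadsworth–Emmons olefination: the benzylic phosphonate anion 18 adds reversibly to the non-enolisable, fully capped aldehyde, and elimination through the less crowded oxaphosphetane should give the E stilbene.

Step 12
Reactants: 19 (E)-2-(allyloxy)-3'-methoxy-4,5',6-tris(methoxymethoxy)-3-(2-methylbut-3-en-2-yl)-2'-(3-methylbut-2-en-1-yl)stilbene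
Product: 20 (E)-3'-methoxy-4,5',6-tris(methoxymethoxy)-3-(2-methylbut-3-en-2-yl)-2'-(3-methylbut-2-en-1-yl)stilben-2-ol
Conditions: Pd(PPh3)4 (5 mol %), morpholine, THF, rt
Reagents that add atoms: none
Why: Tsuji–Trost deallylation: zerovalent palladium ionises the aryl allyl ether to a π-allyl complex that morpholine captures, releasing the phenol under neutral conditions in which the MOM acetals and the prenyl, 1,1-dimethylallyl and stilbene alkenes (none carrying an allylic leaving group) are inert.

Step 13
Reactants: 20 (E)-3'-methoxy-4,5',6-tris(methoxymethoxy)-3-(2-methylbut-3-en-2-yl)-2'-(3-methylbut-2-en-1-yl)stilben-2-ol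
Product: 22 2-[3-methoxy-5-(methoxymethoxy)-2-(3-methylbut-2-en-1-yl)phenyl]-4,6-bis(methoxymethoxy)-7-(2-methylbut-3-en-2-yl)-1-benzofuran, via aryloxy-λ3-iodanyl acetate 21 (not isolated)
Conditions: PhI(OAc)2 (1.1 equiv), MeCN, 0 °C → rt
Reagents that add atoms: none
Why: Oxidative cyclisation of an ortho-hydroxystilbene to a 2-arylbenzofuran by a trivalent iodine reagent, a known reaction type: the single free phenol exchanges for acetate on iodine to give 21, and reductive loss of iodobenzene (a two-electron oxidation) leaves positive charge that is spread over ring A and through C3a and C3 onto C2, the carbon bearing ring B. O1 then bonds to C2 and closes the furan ring; by Baldwin's classification this is a 5-endo-trig attack, but because C2 is by then the terminus of a delocalised 1-oxapentadienyl cation the ring forms in effect by a 4π electrocyclisation, and loss of the proton at C2 makes the ring aromatic. No stereocentre arises, and the E alkene, which places O1 within reach of C2, is consumed. The step needs chemoselectivity: the oxidant must take the phenol–alkene unit and leave the prenyl alkene, the vinyl group and ring B alone. This is secured by the substrate itself, since ring A with one free hydroxyl, two acetal oxygens and the conjugated alkene is much the most electron-rich part, the only hydroxyl able to bind iodine is O1, and isolated alkenes do not react with PhI(OAc)2 unless a strong acid is present. Acetonitrile as a non-nucleophilic solvent and a low starting temperature should keep acetate from adding to ring carbons in competition with the internal oxygen.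

Step 14
Reactants: 22 2-[3-methoxy-5-(methoxymethoxy)-2-(3-methylbut-2-en-1-yl)phenyl]-4,6-bis(methoxymethoxy)-7-(2-methylbut-3-en-2-yl)-1-benzofuran
Product: 23 2-[5-hydroxy-3-methoxy-2-(3-methylbut-2-en-1-yl)phenyl]-7-(2-methylbut-3-en-2-yl)-1-benzofuran-4,6-diol
Conditions: p-TsOH·H2O, MeOH, rt → 40 °C
Reagents that add atoms: none
Why: Acid-catalysed transacetalisation: the three aryl MOM acetals are cleaved in methanol under mild sulfonic acid catalysis, conditions under which a prenyl group without a neighbouring hydroxyl and the poorly basic monosubstituted vinyl group of the 1,1-dimethylallyl unit should neither add methanol nor cyclise.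

**Compound list**

1 | 2,4,6-trihydroxybenzaldehyde | O=Cc1c(O)cc(O)cc1O | starting material
2 | prenyl bromide (1-bromo-3-methylbut-2-ene) | CC(C)=CCBr | starting material
3 | 2,6-dihydroxy-4-[(3-methylbut-2-en-1-yl)oxy]benzaldehyde | O=Cc1c(O)cc(OCC=C(C)C)cc1O | intermediate
4 | 2,6-dihydroxy-3-(2-methylbut-3-en-2-yl)-4-oxocyclohexa-1,5-diene-1-carbaldehyde (ortho-dienone, racemic, not isolated) | O=CC1=C(O)C(C(C)(C)C=C)C(=O)C=C1O | intermediate
5 | 2,4,6-trihydroxy-3-(2-methylbut-3-en-2-yl)benzaldehyde | O=Cc1c(O)cc(O)c(C(C)(C)C=C)c1O | intermediate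
6 | 2-hydroxy-4,6-bis(methoxymethoxy)-3-(2-methylbut-3-en-2-yl)benzaldehyde | O=Cc1c(OCOC)cc(OCOC)c(C(C)(C)C=C)c1O | intermediate
7 | 2-(allyloxy)-4,6-bis(methoxymethoxy)-3-(2-methylbut-3-en-2-yl)benzaldehyde | O=Cc1c(OCOC)cc(OCOC)c(C(C)(C)C=C)c1OCC=C | intermediate
8 | 3-hydroxy-5-methoxybenzaldehyde | COc1cc(O)cc(C=O)c1 | starting material
9 | 2-bromo-5-hydroxy-3-methoxybenzaldehyde | O=Cc1cc(O)cc(OC)c1Br | intermediate
10 | 2-bromo-3-methoxy-5-(methoxymethoxy)benzaldehyde | O=Cc1cc(OCOC)cc(OC)c1Br | intermediate
11 | tributyl(3-methylbut-2-en-1-yl)stannane | CCCC[Sn](CCCC)(CCCC)CC=C(C)C | starting material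
12 | 3-methoxy-5-(methoxymethoxy)-2-(3-methylbut-2-en-1-yl)benzaldehyde | O=Cc1cc(OCOC)cc(OC)c1CC=C(C)C | intermediate
13 | [3-methoxy-5-(methoxymethoxy)-2-(3-methylbut-2-en-1-yl)phenyl]methanol | OCc1cc(OCOC)cc(OC)c1CC=C(C)C | intermediate
14 | 3-methoxy-5-(methoxymethoxy)-2-(3-methylbut-2-en-1-yl)benzyl methanesulfonate (not isolated) | CS(=O)(=O)OCc1cc(OCOC)cc(OC)c1CC=C(C)C | intermediate
15 | 1-(bromomethyl)-3-methoxy-5-(methoxymethoxy)-2-(3-methylbut-2-en-1-yl)benzene | BrCc1cc(OCOC)cc(OC)c1CC=C(C)C | intermediate
16 | triethoxy[3-methoxy-5-(methoxymethoxy)-2-(3-methylbut-2-en-1-yl)benzyl]phosphonium bromide (not isolated) | CCO[P+](OCC)(OCC)Cc1cc(OCOC)cc(OC)c1CC=C(C)C.[Br-] | intermediate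
17 | diethyl [3-methoxy-5-(methoxymethoxy)-2-(3-methylbut-2-en-1-yl)benzyl]phosphonate | CCOP(=O)(OCC)Cc1cc(OCOC)cc(OC)c1CC=C(C)C | intermediate
18 | sodium salt of the benzylic carbanion of 17 (not isolated) | [Na+].CCOP(=O)(OCC)[CH-]c1cc(OCOC)cc(OC)c1CC=C(C)C | intermediate
19 | (E)-2-(allyloxy)-3'-methoxy-4,5',6-tris(methoxymethoxy)-3-(2-methylbut-3-en-2-yl)-2'-(3-methylbut-2-en-1-yl)stilbene | C=CC(C)(C)c1c(OCOC)cc(OCOC)c(/C=C/c2cc(OCOC)cc(OC)c2CC=C(C)C)c1OCC=C | intermediate
20 | (E)-3'-methoxy-4,5',6-tris(methoxymethoxy)-3-(2-methylbut-3-en-2-yl)-2'-(3-methylbut-2-en-1-yl)stilben-2-ol | C=CC(C)(C)c1c(OCOC)cc(OCOC)c(/C=C/c2cc(OCOC)cc(OC)c2CC=C(C)C)c1O | intermediate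
21 | acetoxy(phenyl)-λ3-iodanyl ether of 20 at O2 (not isolated) | C=CC(C)(C)c1c(OCOC)cc(OCOC)c(/C=C/c2cc(OCOC)cc(OC)c2CC=C(C)C)c1OI(OC(C)=O)c1ccccc1 | intermediate
22 | 2-[3-methoxy-5-(methoxymethoxy)-2-(3-methylbut-2-en-1-yl)phenyl]-4,6-bis(methoxymethoxy)-7-(2-methylbut-3-en-2-yl)-1-benzofuran | C=CC(C)(C)c1c(OCOC)cc(OCOC)c2cc(-c3cc(OCOC)cc(OC)c3CC=C(C)C)oc12 | intermediate
23 | 2-[5-hydroxy-3-methoxy-2-(3-methylbut-2-en-1-yl)phenyl]-7-(2-methylbut-3-en-2-yl)-1-benzofuran-4,6-diol | C=CC(C)(C)c1c(O)cc(O)c2cc(-c3cc(O)cc(OC)c3CC=C(C)C)oc12 | target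

**Step count**

Total steps: 14. Longest linear sequence: 10 steps (steps 5 to 14, from 8); the ring A branch (steps 1 to 4) joins at step 11.

**Steps most likely to fail**

1. Step 2 (Claisen rearrangement). At 190 °C the freshly formed ortho-(1,1-dimethylallyl)phenol may react further: a flanking hydroxyl can transfer its hydrogen to the vinyl group, leading to the rearranged side chain or to ring closure to a dihydrofuran. The free polyphenolic aldehyde may also degrade.
 Fallback, from 3 back to 5: the phenols are kept silylated throughout the rearrangement. Heating 3 with excess N,O-bis(trimethylsilyl)acetamide in PhNEt2 should first give 4-[(3-methylbut-2-en-1-yl)oxy]-2,6-bis(trimethylsilyloxy)benzaldehyde F1. The phenol formed by the [3,3] shift is silylated as it appears, giving 3-(2-methylbut-3-en-2-yl)-2,4,6-tris(trimethylsilyloxy)benzaldehyde F2, in which no hydroxyl can reach the vinyl group. K2CO3 in MeOH then removes the three silyl groups to give 5.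

2. Step 13 (oxidative cyclisation). The oxidised ring A may be intercepted at carbon by acetate or traces of water (at C5 or C7), leading to quinoid products, or may couple intermolecularly, before O1 reaches C2.
 Fallback, from 20 back to 22: the alkene is activated in place of the phenol. I2 and K2CO3 in THF at 0 °C should bring about anti iodoetherification, the phenoxide oxygen opening the iodonium ion at the carbon bearing ring B, to give racemic trans-3-iodo-2-[3-methoxy-5-(methoxymethoxy)-2-(3-methylbut-2-en-1-yl)phenyl]-4,6-bis(methoxymethoxy)-7-(2-methylbut-3-en-2-yl)-2,3-dihydro-1-benzofuran F3. Warming with K2CO3 then eliminates HI, by ionisation of the C3–I bond (benzylic to the electron-rich ring A) and loss of the C2 proton, to give 22.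

3. Step 5 (bromination). Bromine may enter ortho to the hydroxyl (C2 or C4 of 8) in competition with the wanted para attack, or a second bromine may be introduced.
 Fallback, from 8 back to 12 (steps 5 to 7 are bypassed): the site is fixed by directed metalation in place of electrophilic substitution.
 - TIPSCl and imidazole in DMF give 3-methoxy-5-(triisopropylsilyloxy)benzaldehyde F4.
 - LiN(Me)CH2CH2NMe2 (from N,N,N'-trimethylethylenediamine and n-BuLi) adds to the formyl group to give the lithium α-amino alkoxide F5 (not isolated).
 - n-BuLi then removes the ring proton between this chelating group and the methoxy group, the bulky and poorly coordinating silyl ether shielding the other two positions, to give the C2-lithiated α-amino alkoxide F6 (not isolated).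
 - Alkylation with prenyl bromide 2 (10 mol % CuBr·SMe2) and aqueous work-up return the aldehyde as 3-methoxy-2-(3-methylbut-2-en-1-yl)-5-(triisopropylsilyloxy)benzaldehyde F7.
 - TBAF in THF gives 5-hydroxy-3-methoxy-2-(3-methylbut-2-en-1-yl)benzaldehyde F8, and MOMCl with i-Pr2NEt gives 12.

**Further compounds**

F1 | step 2 | 4-[(3-methylbut-2-en-1-yl)oxy]-2,6-bis(trimethylsilyloxy)benzaldehyde | O=Cc1c(O[Si](C)(C)C)cc(OCC=C(C)C)cc1O[Si](C)(C)C
F2 | step 2 | 3-(2-methylbut-3-en-2-yl)-2,4,6-tris(trimethylsilyloxy)benzaldehyde | O=Cc1c(O[Si](C)(C)C)cc(O[Si](C)(C)C)c(C(C)(C)C=C)c1O[Si](C)(C)C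
F3 | step 13 | trans-3-iodo-2-[3-methoxy-5-(methoxymethoxy)-2-(3-methylbut-2-en-1-yl)phenyl]-4,6-bis(methoxymethoxy)-7-(2-methylbut-3-en-2-yl)-2,3-dihydro-1-benzofuran (racemic, one enantiomer drawn) | I[C@@H]1c2c(OCOC)cc(OCOC)c(C(C)(C)C=C)c2O[C@H]1c3cc(OCOC)cc(OC)c3CC=C(C)C
F4 | step 5 | 3-methoxy-5-(triisopropylsilyloxy)benzaldehyde | COc1cc(C=O)cc(O[Si](C(C)C)(C(C)C)C(C)C)c1
F5 | step 5 | lithium α-amino alkoxide from F4 and LiN(Me)CH2CH2NMe2 (racemic, not isolated) | COc1cc(cc(O[Si](C(C)C)(C(C)C)C(C)C)c1)C(O[Li])N(C)CCN(C)C
F6 | step 5 | C2-lithiated α-amino alkoxide (racemic, not isolated) | COc1cc(O[Si](C(C)C)(C(C)C)C(C)C)cc(C(O[Li])N(C)CCN(C)C)c1[Li]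
F7 | step 5 | 3-methoxy-2-(3-methylbut-2-en-1-yl)-5-(triisopropylsilyloxy)benzaldehyde | COc1cc(O[Si](C(C)C)(C(C)C)C(C)C)cc(C=O)c1CC=C(C)C
F8 | step 5 | 5-hydroxy-3-methoxy-2-(3-methylbut-2-en-1-yl)benzaldehyde | COc1cc(O)cc(C=O)c1CC=C(C)C
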